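**Retrosynthetic overview**
1. The last step only unmasks the B-ring phenol (4'-O-silyl ether). Ring B is bought.
2. Rings C and A are cut together at O1–C8a, C4a–C8a and C7–C8. This gives an open-chain (S)-7-aryl-7-hydroxy-3,5-dioxo-2-prenylheptanoate and a propionamide acetal, which supplies C8a, C8 and the 8-CH3.
3. Forward ring order: pyranone C forms first and benzenoid A second, in the same flask. O1 is tied to the carbon that carries the ethyl group, which fixes 8-Me/6-prenyl.
4. The chain is cut at C4–C4a (Claisen): an (S)-β-hydroxy ester plus the dianion of tert-butyl 2-prenylacetoacetate.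
5. C2 comes from a catalytic enantioselective acetate aldol on 4-silyloxybenzaldehyde. The C2–O bond is never broken afterwards.

Assumption: 4, 5 and 10 are bought as catalogue reagents, and the prenyl-bearing sp3 carbon in 3, 9, 11 and 12 is an inconsequential epimer mixture that is erased on aromatisation.

**Step 1**
Reactants: 1 tert-butyl acetoacetate; 2 prenyl bromide (1-bromo-3-methylbut-2-ene)
Product: 3 tert-butyl 2-acetyl-5-methylhex-4-enoate (racemic)
Conditions: K2CO3 (1.2 equiv), acetone, reflux, 6 h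
Reagents that add atoms: none
Why: Acetoacetic ester alkylation (SN2 of the stabilised enolate on the primary allylic bromide) gives C-monoalkylation, and the new centre is racemic and disappears in step 4.

**Step 2**
Reactants: 4 4-(tert-butyldimethylsilyloxy)benzaldehyde; 5 1-(tert-butyldimethylsilyloxy)-1-methoxyethene
Product: 7 methyl (3S)-3-[4-(tert-butyldimethylsilyloxy)phenyl]-3-hydroxypropanoate, via trichlorosilyl aldolate 6 (not isolated)
Conditions: SiCl4 (1.1 equiv), dimeric BINAM-derived bisphosphoramide (5 mol %, the antipode that leaves the Si face open), CH2Cl2, −78 °C; sat. aq NaHCO3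
Reagents that add atoms: none
Why: In this catalytic enantioselective Mukaiyama acetate aldol (Lewis-base-activated SiCl4), the chiral phosphoramide·SiCl3+ complex binds the aldehyde and admits the ketene acetal only from the Si face, which sets the (S)-carbinol that becomes C2.

**Step 3**
Reactants: 3 tert-butyl 2-acetyl-5-methylhex-4-enoate; 7 methyl (3S)-3-[4-(tert-butyldimethylsilyloxy)phenyl]-3-hydroxypropanoate
Product: 9 tert-butyl (7S)-7-[4-(tert-butyldimethylsilyloxy)phenyl]-7-hydroxy-2-(3-methylbut-2-enyl)-3,5-dioxoheptanoate, via dilithium dianion 8 (not isolated)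
Conditions: 3 (2.5 equiv), LDA (5.1 equiv), THF, −78 → 0 °C; then 7 (1 equiv, pre-lithiated with LDA 1.0 equiv), −78 → 0 °C; AcOH quench at −78 °C. Product used crude or after a fast column.
Reagents that add atoms: none
Why: In this crossed Claisen γ-acylation of a β-keto ester dianion (Huckin–Weiler type), the terminal carbanion is the most nucleophilic site and attacks the methyl ester, the product is stored as its enolate, and the carbinol centre is untouched because an ester aldolate does not retro-aldolise at or below 0 °C.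

**Step 4 (key step)**
Reactants: 9 tert-butyl (7S)-7-[4-(tert-butyldimethylsilyloxy)phenyl]-7-hydroxy-2-(3-methylbut-2-enyl)-3,5-dioxoheptanoate; 10 N,N-dimethylpropionamide dimethyl acetal (1,1-dimethoxy-N,N-dimethylpropan-1-amine)
Product: 14 (2S)-2-[4-(tert-butyldimethylsilyloxy)phenyl]-5,7-dihydroxy-8-methyl-6-(3-methylbut-2-enyl)chroman-4-one, via enaminone 11 (not isolated), via dihydropyranone 12 (not isolated), via dienylketene 13 (not isolated)
Conditions: 10 (1.05 equiv), xylenes (0.02 M), 4 Å MS, 23 °C, 3 h; N2 sparge; then 140 °C with slow distillation, 4–8 h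
Reagents that add atoms: none
Why: Proposed new method: the amide acetal condenses at the most acidic CH2 (C4a, between the two ketones) to give push–pull enaminone 11; the C2 carbinol oxygen then displaces Me2NH at C8a by 6-endo addition–elimination, which is the known Maitland–Japp-type dihydropyranone synthesis from δ-hydroxy-β-dicarbonyls and amide acetals, leaves the C2–O bond intact so (S) is retained, and can only place O1 next to the ethyl-bearing carbon, fixing 8-Me/6-prenyl; on heating, the tert-butyl β-keto ester of 12 loses t-BuOH to an acylketene as in thermal transacetoacetylation, and its vinylogous enol 13, held by the C5–OH···O=C4 hydrogen bond with the ketene carbon over C8, closes by 6π-electrocyclisation and tautomerises to the phenol, the same terminating event as in the Danheiser benzannulation.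

**Step 5**
Reactants: 14 (2S)-2-[4-(tert-butyldimethylsilyloxy)phenyl]-5,7-dihydroxy-8-methyl-6-(3-methylbut-2-enyl)chroman-4-one
Product: 15 (2S)-5,7-dihydroxy-2-(4-hydroxyphenyl)-8-methyl-6-(3-methylbut-2-enyl)chroman-4-one (target)
Conditions: TBAF (1.1 equiv), AcOH (1.2 equiv), THF, 0 °C, 20 min
Reagents that add atoms: none
Why: Fluoride-induced cleavage of the aryl silyl ether is buffered with AcOH, so no phenoxide or C3 enolate builds up, which leaves the prenyl group intact and stops C2 from epimerising by retro-oxa-Michael opening.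

**Compound list**
1 | tert-butyl acetoacetate | CC(=O)CC(=O)OC(C)(C)C | starting material
2 | prenyl bromide | CC(C)=CCBr | starting material
3 | tert-butyl 2-acetyl-5-methylhex-4-enoate (racemic) | CC(=O)C(CC=C(C)C)C(=O)OC(C)(C)C | intermediate
4 | 4-(tert-butyldimethylsilyloxy)benzaldehyde | O=Cc1ccc(O[Si](C)(C)C(C)(C)C)cc1 | starting material
5 | 1-(tert-butyldimethylsilyloxy)-1-methoxyethene | C=C(OC)O[Si](C)(C)C(C)(C)C | starting material
6 | methyl (3S)-3-[4-(tert-butyldimethylsilyloxy)phenyl]-3-(trichlorosilyloxy)propanoate (not isolated) | COC(=O)C[C@H](O[Si](Cl)(Cl)Cl)c1ccc(O[Si](C)(C)C(C)(C)C)cc1 | intermediate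
7 | methyl (3S)-3-[4-(tert-butyldimethylsilyloxy)phenyl]-3-hydroxypropanoate | COC(=O)C[C@H](O)c1ccc(O[Si](C)(C)C(C)(C)C)cc1 | intermediate
8 | dilithium dianion of 3 (not isolated) | [Li+].[Li+].C=C([O-])C(CC=C(C)C)=C([O-])OC(C)(C)C | intermediate
9 | tert-butyl (7S)-7-[4-(tert-butyldimethylsilyloxy)phenyl]-7-hydroxy-2-(3-methylbut-2-enyl)-3,5-dioxoheptanoate (C2 epimers, largely enolised) | CC(C)=CCC(C(=O)OC(C)(C)C)C(=O)CC(=O)C[C@H](O)c1ccc(O[Si](C)(C)C(C)(C)C)cc1 | intermediate
10 | N,N-dimethylpropionamide dimethyl acetal | CCC(OC)(OC)N(C)C | starting material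
11 | tert-butyl (7S)-4-[1-(dimethylamino)propylidene]-7-[4-(tert-butyldimethylsilyloxy)phenyl]-7-hydroxy-2-(3-methylbut-2-enyl)-3,5-dioxoheptanoate (not isolated) | CC(C)=CCC(C(=O)OC(C)(C)C)C(=O)C(=C(CC)N(C)C)C(=O)C[C@H](O)c1ccc(O[Si](C)(C)C(C)(C)C)cc1 | intermediate
12 | tert-butyl 2-{[(2S)-2-[4-(tert-butyldimethylsilyloxy)phenyl]-6-ethyl-4-oxo-3,4-dihydro-2H-pyran-5-yl]carbonyl}-5-methylhex-4-enoate (not isolated) | CCC1=C(C(=O)C(CC=C(C)C)C(=O)OC(C)(C)C)C(=O)C[C@@H](c2ccc(O[Si](C)(C)C(C)(C)C)cc2)O1 | intermediate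
13 | (6S)-6-[4-(tert-butyldimethylsilyloxy)phenyl]-2-ethylidene-3-[1-hydroxy-2-(oxomethylidene)-5-methylhex-4-enylidene]oxan-4-one, the chelated dienylketene (not isolated) | CC=C1O[C@H](c2ccc(O[Si](C)(C)C(C)(C)C)cc2)CC(=O)C1=C(O)C(CC=C(C)C)=C=O | intermediate
14 | (2S)-2-[4-(tert-butyldimethylsilyloxy)phenyl]-5,7-dihydroxy-8-methyl-6-(3-methylbut-2-enyl)chroman-4-one | CC(C)=CCc1c(O)c(C)c2c(c1O)C(=O)C[C@@H](c1ccc(O[Si](C)(C)C(C)(C)C)cc1)O2 | intermediate
15 | (2S)-5,7,4'-trihydroxy-8-methyl-6-prenylflavanone | CC(C)=CCc1c(O)c(C)c2c(c1O)C(=O)C[C@@H](c1ccc(O)cc1)O2 | target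

**Totals**
- Total step count: 5.
- Longest linear sequence: 4 (steps 2, 3, 4, 5). Step 1 runs in parallel.

**Steps most likely to fail**

*Step 4.*
- Risk: the ketene arm of 13 may be captured by the C4 enol oxygen to give a 2-pyranone instead of by C8. Compound 12 may also partly racemise by retro-oxa-Michael opening while Me2NH is still present.
- Fallback (sets out from 7, returns at 14): move the last ring bond to C4a–C5, where no oxygen nucleophile can reach the ketene.
- Commercial tert-butyl 3-oxopentanoate is prenylated with 2 (K2CO3, acetone) to tert-butyl 2-(3-methylbut-2-enyl)-3-oxopentanoate F1.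
- The dianion of F1 (LDA) is acetylated at C4 with N-methoxy-N-methylacetamide to tert-butyl 4-methyl-2-(3-methylbut-2-enyl)-3,5-dioxohexanoate F2.
- The trianion of F2 (LDA, 3.1 equiv) is acylated at its terminal CH3 by 7 to tert-butyl (9S)-9-[4-(tert-butyldimethylsilyloxy)phenyl]-9-hydroxy-4-methyl-2-(3-methylbut-2-enyl)-3,5,7-trioxononanoate F3.
- PPTS and 4 Å MS in toluene at room temperature cyclodehydrate the δ-hydroxy-β-diketone to tert-butyl 2-(3-methylbut-2-enyl)-3-oxo-4-[(2S)-2-[4-(tert-butyldimethylsilyloxy)phenyl]-4-oxo-3,4-dihydro-2H-pyran-6-yl]pentanoate F4.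
- Heating F4 in xylenes generates the acylketene, which closes onto the nucleophilic α-carbon of the vinylogous ester and aromatises to 14.

*Step 3.*
- Risk: proton transfer and the deactivating β-alkoxide may stall the Claisen reaction, and the released LiOMe may attack the aryl silyl ether.
- Fallback (sets out from 7, returns at 9): replace the ester condensation by a ketone synthesis through a chelated tetrahedral intermediate.
- Compound 7 is converted with MeNHOMe·HCl and i-PrMgCl (THF, −20 °C) into (3S)-3-[4-(tert-butyldimethylsilyloxy)phenyl]-3-hydroxy-N-methoxy-N-methylpropanamide F5.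
- F5 is treated with dianion 8 (2.2 equiv). Nothing is expelled until the acidic quench, which then delivers 9.

*Step 2.*
- Risk: the enantioselectivity may be insufficient with this electron-rich aldehyde.
- Fallback (sets out from 4, returns at 7): make the C–C bond without stereocontrol and set C2 by reduction.
- Roskamp homologation of 4 with methyl diazoacetate (cat. SnCl2, CH2Cl2) gives methyl 3-[4-(tert-butyldimethylsilyloxy)phenyl]-3-oxopropanoate F6.
- Noyori hydrogenation of F6 (RuCl2[(R)-BINAP], H2, MeOH) gives 7. For aryl β-keto esters the (R)-ligand delivers the (S)-carbinol.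

**Further compounds**
F1 | step 4 | tert-butyl 2-(3-methylbut-2-enyl)-3-oxopentanoate | CCC(=O)C(CC=C(C)C)C(=O)OC(C)(C)C
F2 | step 4 | tert-butyl 4-methyl-2-(3-methylbut-2-enyl)-3,5-dioxohexanoate | CC(=O)C(C)C(=O)C(CC=C(C)C)C(=O)OC(C)(C)C
F3 | step 4 | tert-butyl (9S)-9-[4-(tert-butyldimethylsilyloxy)phenyl]-9-hydroxy-4-methyl-2-(3-methylbut-2-enyl)-3,5,7-trioxononanoate | CC(C)=CCC(C(=O)OC(C)(C)C)C(=O)C(C)C(=O)CC(=O)C[C@H](O)c1ccc(O[Si](C)(C)C(C)(C)C)cc1
F4 | step 4 | tert-butyl 2-(3-methylbut-2-enyl)-3-oxo-4-[(2S)-2-[4-(tert-butyldimethylsilyloxy)phenyl]-4-oxo-3,4-dihydro-2H-pyran-6-yl]pentanoate | CC(C(=O)C(CC=C(C)C)C(=O)OC(C)(C)C)C1=CC(=O)C[C@@H](c2ccc(O[Si](C)(C)C(C)(C)C)cc2)O1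
F5 | step 3 | (3S)-3-[4-(tert-butyldimethylsilyloxy)phenyl]-3-hydroxy-N-methoxy-N-methylpropanamide | CON(C)C(=O)C[C@H](O)c1ccc(O[Si](C)(C)C(C)(C)C)cc1
F6 | step 2 | methyl 3-[4-(tert-butyldimethylsilyloxy)phenyl]-3-oxopropanoate | COC(=O)CC(=O)c1ccc(O[Si](C)(C)C(C)(C)C)cc1
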